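## Retrosynthetic overview

1. The three phenols are unveiled last from a tris(methoxymethyl) ether. Rings A and B are bought as aromatic starting materials, so ring C is the only ring the route forms, and it is formed last.
2. Ring C is made in one operation by clipping an enantiopure four-atom chain O1–C2–C3–C4 across the adjacent ring A carbons C8a and C4a of an aryne. The chain is an (S)-β-silyloxy N-methoxy-N-methylamide that already carries ring B and the C2 stereocentre. O1–C8a and C4–C4a form together, which also joins the two prenylated halves.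
3. Enabling feature: in ring C the nucleophilic O1 and the acyl carbon C4 stand 1,3 to each other and meet ring A at the ortho pair C8a/C4a, and the C5 oxygen sits directly next to C4a. In a C4a≡C8a aryne this oxygen sends the alkoxide to C8a and leaves the carbanion at C4a, so the 6-prenyl (not 8-prenyl) pattern is fixed by the aryne.
4. Aryne precursor (ring A): resorcinol → bis-MOM ether → C2 prenylation by directed metalation → C–H borylation/oxidation para to the prenyl group → carbamate-directed ortho-silylation (the phenol is symmetric, both ortho positions are equivalent) → silylaryl triflate.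
5. Chain (ring B, C2): 3-bromo-4-hydroxyacetophenone → MOM ether → Stille prenylation → Claisen condensation → asymmetric transfer hydrogenation (sets C2) → N-methoxy-N-methylamide → TMS ether.

Key step: step 13

Remark: the descriptor in the given structure corresponds to (2S); resorcinol, 1-(3-bromo-4-hydroxyphenyl)ethan-1-one and tributyl(3-methylbut-2-en-1-yl)stannane are taken as commercial.

## Route

Step 1
Reactants: 1 resorcinol
Product: 2 1,3-bis(methoxymethoxy)benzene
Conditions: MOMCl (2.5 equiv), i-Pr2NEt, CH2Cl2, 0 °C → rt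
Reagents that add atoms: chloromethyl methyl ether, COCCl
Why: Amine-mediated O-alkylation of both phenols with the α-chloro ether (acetal protection) gives groups that direct ortho-metalation and are inert to fluoride.

Step 2
Reactants: 2 1,3-bis(methoxymethoxy)benzene
Product: 4 1,3-bis(methoxymethoxy)-2-(3-methylbut-2-en-1-yl)benzene, via aryllithium 3 (not isolated)
Conditions: n-BuLi, THF, 0 °C → rt; then CuBr·SMe2 (10 mol%), prenyl bromide, −78 °C → rt
Reagents that add atoms: 1-bromo-3-methylbut-2-ene, CC(C)=CCBr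
Why: Directed ortho-metalation at the doubly activated C–H between the two OMOM groups, then copper-catalysed SN2 allylation at the primary carbon of the allylic bromide, should give the linear prenyl arene.

Step 3
Reactants: 4 1,3-bis(methoxymethoxy)-2-(3-methylbut-2-en-1-yl)benzene
Product: 6 3,5-bis(methoxymethoxy)-4-(3-methylbut-2-en-1-yl)phenol, via aryl boronate 5 (not isolated)
Conditions: B2pin2 (1.0 equiv), [Ir(OMe)(cod)]2 (1.5 mol%), 4,4'-di-tert-butyl-2,2'-bipyridine (3 mol%), THF, 65 °C; then 30% H2O2, 2 M NaOH, 0 °C → rt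
Reagents that add atoms: hydrogen peroxide, OO
Why: Iridium-catalysed aromatic C–H borylation is sterically controlled and should reach only the one C–H without an ortho substituent (para to the prenyl group), and alkaline peroxide oxidation of the C–B bond, which leaves the trisubstituted alkene alone, gives the phenol.

Step 4
Reactants: 6 3,5-bis(methoxymethoxy)-4-(3-methylbut-2-en-1-yl)phenol
Product: 7 3,5-bis(methoxymethoxy)-4-(3-methylbut-2-en-1-yl)phenyl N-(propan-2-yl)carbamate
Conditions: i-PrNCO, Et3N (cat.), CH2Cl2, rt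
Reagents that add atoms: 2-isocyanatopropane, CC(C)N=C=O
Why: Amine-catalysed addition of the phenol to the isocyanate (carbamoylation) installs a strong ortho-directing group that can later be removed under mild base.

Step 5
Reactants: 7 3,5-bis(methoxymethoxy)-4-(3-methylbut-2-en-1-yl)phenyl N-(propan-2-yl)carbamate
Product: 11 3,5-bis(methoxymethoxy)-4-(3-methylbut-2-en-1-yl)-2-(trimethylsilyl)phenyl N-(propan-2-yl)carbamate, via N-silyl carbamate 8 (not isolated), via aryllithium 9 (not isolated), via bis-silyl carbamate 10 (not isolated)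
Conditions: TBSOTf (1.05 equiv), TMEDA, Et2O, 0 °C → rt; n-BuLi (2.2 equiv), TMEDA, −78 °C; TMSCl, −78 °C → rt; 10% aq citric acid work-up
Reagents that add atoms: chlorotrimethylsilane, C[Si](C)(C)Cl
Why: Directed ortho-metalation of the in situ N-silylated carbamate at one of the two equivalent ring C–H positions (each flanked by the carbamate and an OMOM group), C-silylation, and hydrolysis of the N–Si bond on work-up should give the ortho-silyl carbamate.

Step 6
Reactants: 11 3,5-bis(methoxymethoxy)-4-(3-methylbut-2-en-1-yl)-2-(trimethylsilyl)phenyl N-(propan-2-yl)carbamate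
Product: 13 3,5-bis(methoxymethoxy)-4-(3-methylbut-2-en-1-yl)-2-(trimethylsilyl)phenyl trifluoromethanesulfonate, via silyl phenol 12 (not isolated)
Conditions: DBU, Et2NH, MeCN, 40 °C; then PhNTf2, rt
Reagents that add atoms: N-phenylbis(trifluoromethanesulfonimide), FC(F)(F)S(=O)(=O)N(c1ccccc1)S(=O)(=O)C(F)(F)F
Why: E1cB cleavage of the N-monosubstituted carbamate (the isocyanate is scavenged by diethylamine) and O-sulfonylation of the freed phenoxide in the same flask should give the ortho-silylaryl triflate.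

Step 7
Reactants: 14 1-(3-bromo-4-hydroxyphenyl)ethan-1-one
Product: 15 1-[3-bromo-4-(methoxymethoxy)phenyl]ethan-1-one
Conditions: MOMCl, i-Pr2NEt, CH2Cl2, 0 °C → rt
Reagents that add atoms: chloromethyl methyl ether, COCCl
Why: O-alkylation of the phenol with the α-chloro ether (acetal protection) masks the ring B phenol in a form that survives fluoride and is removed together with the ring A groups.

Step 8
Reactants: 15 1-[3-bromo-4-(methoxymethoxy)phenyl]ethan-1-one
Product: 16 1-[4-(methoxymethoxy)-3-(3-methylbut-2-en-1-yl)phenyl]ethan-1-one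
Conditions: tributyl(3-methylbut-2-en-1-yl)stannane, Pd(PPh3)4 (5 mol%), DMF, 90 °C
Reagents that add atoms: tributyl(3-methylbut-2-en-1-yl)stannane, CCCC[Sn](CCCC)(CCCC)CC=C(C)C
Why: Stille cross-coupling of the acyl-activated aryl bromide, with reductive elimination at the less hindered primary allyl terminus, should give the linear prenyl arene.

Step 9
Reactants: 16 1-[4-(methoxymethoxy)-3-(3-methylbut-2-en-1-yl)phenyl]ethan-1-one
Product: 17 methyl 3-[4-(methoxymethoxy)-3-(3-methylbut-2-en-1-yl)phenyl]-3-oxopropanoate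
Conditions: NaH (2.5 equiv), (MeO)2CO, THF, reflux; AcOH quench
Reagents that add atoms: dimethyl carbonate, COC(=O)OC
Why: Crossed Claisen condensation of the ketone enolate with dimethyl carbonate, driven by deprotonation of the β-keto ester, should give the β-keto ester.

Step 10
Reactants: 17 methyl 3-[4-(methoxymethoxy)-3-(3-methylbut-2-en-1-yl)phenyl]-3-oxopropanoate
Product: 18 methyl (3S)-3-hydroxy-3-[4-(methoxymethoxy)-3-(3-methylbut-2-en-1-yl)phenyl]propanoate
Conditions: RuCl[(S,S)-TsDPEN](p-cymene) (1 mol%), HCO2H/Et3N (5:2), DMF, 30 °C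
Reagents that add atoms: none
Why: Noyori–Ikariya asymmetric transfer hydrogenation of the aryl ketone, in which the (S,S)-catalyst is expected, as with aryl alkyl ketones, to deliver hydride to the face that gives the (S)-benzylic alcohol (aryl group held toward the η6-arene in the six-membered transition state), sets the future C2 and leaves the alkene untouched.

Step 11
Reactants: 18 methyl (3S)-3-hydroxy-3-[4-(methoxymethoxy)-3-(3-methylbut-2-en-1-yl)phenyl]propanoate
Product: 19 (3S)-3-hydroxy-N-methoxy-N-methyl-3-[4-(methoxymethoxy)-3-(3-methylbut-2-en-1-yl)phenyl]propanamide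
Conditions: MeNH(OMe)·HCl, i-PrMgCl, THF, −20 → 0 °C; aq NH4Cl
Reagents that add atoms: N,O-dimethylhydroxylamine hydrochloride, CNOC.Cl
Why: Aminolysis of the ester by the chloromagnesium amide (ester to N-methoxy-N-methylamide) at low temperature should not touch the carbinol centre, which is held as its magnesium alkoxide.

Step 12
Reactants: 19 (3S)-3-hydroxy-N-methoxy-N-methyl-3-[4-(methoxymethoxy)-3-(3-methylbut-2-en-1-yl)phenyl]propanamide
Product: 20 (3S)-N-methoxy-N-methyl-3-[4-(methoxymethoxy)-3-(3-methylbut-2-en-1-yl)phenyl]-3-[(trimethylsilyl)oxy]propanamide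
Conditions: 1-(trimethylsilyl)imidazole, CH2Cl2, rt
Reagents that add atoms: 1-(trimethylsilyl)imidazole, C[Si](C)(C)n1ccnc1
Why: Neutral O-silylation of the secondary alcohol removes the only O–H proton and makes the alkoxide releasable by fluoride.

Step 13
Reactants: 13 3,5-bis(methoxymethoxy)-4-(3-methylbut-2-en-1-yl)-2-(trimethylsilyl)phenyl trifluoromethanesulfonate; 20 (3S)-N-methoxy-N-methyl-3-[4-(methoxymethoxy)-3-(3-methylbut-2-en-1-yl)phenyl]-3-[(trimethylsilyl)oxy]propanamide
Product: 25 (2S)-5,7-bis(methoxymethoxy)-2-[4-(methoxymethoxy)-3-(3-methylbut-2-en-1-yl)phenyl]-6-(3-methylbut-2-en-1-yl)-2,3-dihydro-4H-1-benzopyran-4-one, via aryne 21 (not isolated), via cesium alkoxide 22 (not isolated), via arylcesium 23 (not isolated), via hemiaminal alkoxide 24 (not isolated)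
Conditions: CsF (4 equiv), 18-crown-6 (4 equiv), THF, 0 °C → rt, 13 (1.3 equiv) added slowly; then AcOH/NaOAc buffer (pH 5), 0 °C
Reagents that add atoms: none
Why: Proposed new method: fluoride strips both silyl groups, so the cesium alkoxide 22 and the 3-alkoxyaryne 21 appear together in an aprotic medium; 22 adds to the aryne carbon C8a (remote from the C5 OMOM group), the resulting C4a carbanion 23 adds to the N-methoxy-N-methylamide carbonyl, and the tetrahedral adduct 24 releases the ring C ketone only on buffered work-up. The closest known reaction types are the anionic annulation of arynes with salicylate esters to xanthones and the insertion of arynes into the N–C(O) bond of β-lactams to give 2,3-dihydroquinolin-4-ones; an aliphatic β-oxy amide has not been used in this way. Ring C closes in a stepwise anionic [4+2] sense: intermolecular O1–C8a bond formation, then 6-exo-trig addition of the aryl carbanion to the amide carbonyl (C4a–C4). No stereocentre is created: C2 keeps the S configuration set in step 10 because its C–O bond is never broken, and C4 stays sp3 (no enolisable ketone, hence no retro-oxa-Michael opening) until the quench. The step needs regioselective addition to the aryne, secured by the inductive and distortion effect of the C5 oxygen next to C4a, and acylation of 23 faster than protonation, secured by the absence of any O–H (silyl ether, THF in place of MeCN) and by the six-membered transition state.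

Step 14
Reactants: 25 (2S)-5,7-bis(methoxymethoxy)-2-[4-(methoxymethoxy)-3-(3-methylbut-2-en-1-yl)phenyl]-6-(3-methylbut-2-en-1-yl)-2,3-dihydro-4H-1-benzopyran-4-one
Product: 26 (2S)-5,7-dihydroxy-2-[4-hydroxy-3-(3-methylbut-2-en-1-yl)phenyl]-6-(3-methylbut-2-en-1-yl)-2,3-dihydro-4H-1-benzopyran-4-one
Conditions: 3 M aq HCl, MeOH, 40 °C
Reagents that add atoms: none
Why: Acid-catalysed transacetalisation of the three aryl MOM ethers to methanol should free the phenols under conditions mild enough to spare the prenyl groups and the C2 centre.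

## Compound list

1 | resorcinol (benzene-1,3-diol) | Oc1cccc(O)c1 | starting material
2 | 1,3-bis(methoxymethoxy)benzene | COCOc1cccc(OCOC)c1 | intermediate
3 | [2,6-bis(methoxymethoxy)phenyl]lithium | COCOc1cccc(OCOC)c1[Li] | intermediate
4 | 1,3-bis(methoxymethoxy)-2-(3-methylbut-2-en-1-yl)benzene | COCOc1cccc(OCOC)c1CC=C(C)C | intermediate
5 | 2-[3,5-bis(methoxymethoxy)-4-(3-methylbut-2-en-1-yl)phenyl]-4,4,5,5-tetramethyl-1,3,2-dioxaborolane | COCOc1cc(B2OC(C)(C)C(C)(C)O2)cc(OCOC)c1CC=C(C)C | intermediate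
6 | 3,5-bis(methoxymethoxy)-4-(3-methylbut-2-en-1-yl)phenol | COCOc1cc(O)cc(OCOC)c1CC=C(C)C | intermediate
7 | 3,5-bis(methoxymethoxy)-4-(3-methylbut-2-en-1-yl)phenyl N-(propan-2-yl)carbamate | CC(C)NC(=O)Oc1cc(OCOC)c(CC=C(C)C)c(OCOC)c1 | intermediate
8 | 3,5-bis(methoxymethoxy)-4-(3-methylbut-2-en-1-yl)phenyl N-(tert-butyldimethylsilyl)-N-(propan-2-yl)carbamate | CC(C)N(C(=O)Oc1cc(OCOC)c(CC=C(C)C)c(OCOC)c1)[Si](C)(C)C(C)(C)C | intermediate
9 | 2-lithio derivative of 8 (lithium between the carbamate and an OMOM group) | CC(C)N(C(=O)Oc1cc(OCOC)c(CC=C(C)C)c(OCOC)c1[Li])[Si](C)(C)C(C)(C)C | intermediate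
10 | 3,5-bis(methoxymethoxy)-4-(3-methylbut-2-en-1-yl)-2-(trimethylsilyl)phenyl N-(tert-butyldimethylsilyl)-N-(propan-2-yl)carbamate | CC(C)N(C(=O)Oc1cc(OCOC)c(CC=C(C)C)c(OCOC)c1[Si](C)(C)C)[Si](C)(C)C(C)(C)C | intermediate
11 | 3,5-bis(methoxymethoxy)-4-(3-methylbut-2-en-1-yl)-2-(trimethylsilyl)phenyl N-(propan-2-yl)carbamate | CC(C)NC(=O)Oc1cc(OCOC)c(CC=C(C)C)c(OCOC)c1[Si](C)(C)C | intermediate
12 | 3,5-bis(methoxymethoxy)-4-(3-methylbut-2-en-1-yl)-2-(trimethylsilyl)phenol | COCOc1cc(O)c([Si](C)(C)C)c(OCOC)c1CC=C(C)C | intermediate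
13 | 3,5-bis(methoxymethoxy)-4-(3-methylbut-2-en-1-yl)-2-(trimethylsilyl)phenyl trifluoromethanesulfonate | COCOc1cc(OS(=O)(=O)C(F)(F)F)c([Si](C)(C)C)c(OCOC)c1CC=C(C)C | intermediate
14 | 1-(3-bromo-4-hydroxyphenyl)ethan-1-one | CC(=O)c1ccc(O)c(Br)c1 | starting material
15 | 1-[3-bromo-4-(methoxymethoxy)phenyl]ethan-1-one | CC(=O)c1ccc(OCOC)c(Br)c1 | intermediate
16 | 1-[4-(methoxymethoxy)-3-(3-methylbut-2-en-1-yl)phenyl]ethan-1-one | CC(=O)c1ccc(OCOC)c(CC=C(C)C)c1 | intermediate
17 | methyl 3-[4-(methoxymethoxy)-3-(3-methylbut-2-en-1-yl)phenyl]-3-oxopropanoate | COC(=O)CC(=O)c1ccc(OCOC)c(CC=C(C)C)c1 | intermediate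
18 | methyl (3S)-3-hydroxy-3-[4-(methoxymethoxy)-3-(3-methylbut-2-en-1-yl)phenyl]propanoate | CC(C)=CCc1cc([C@H](CC(=O)OC)O)ccc1OCOC | intermediate
19 | (3S)-3-hydroxy-N-methoxy-N-methyl-3-[4-(methoxymethoxy)-3-(3-methylbut-2-en-1-yl)phenyl]propanamide | CC(C)=CCc1cc([C@H](CC(=O)N(C)OC)O)ccc1OCOC | intermediate
20 | (3S)-N-methoxy-N-methyl-3-[4-(methoxymethoxy)-3-(3-methylbut-2-en-1-yl)phenyl]-3-[(trimethylsilyl)oxy]propanamide | CC(C)=CCc1cc([C@H](CC(=O)N(C)OC)O[Si](C)(C)C)ccc1OCOC | intermediate
21 | 1,2-didehydro-3,5-bis(methoxymethoxy)-4-(3-methylbut-2-en-1-yl)benzene (aryne) | COCOC1=C(CC=C(C)C)C(OCOC)=CC#C1 | intermediate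
22 | cesium (1S)-3-[methoxy(methyl)amino]-1-[4-(methoxymethoxy)-3-(3-methylbut-2-en-1-yl)phenyl]-3-oxopropan-1-olate | CC(C)=CCc1cc([C@H](CC(=O)N(C)OC)[O-])ccc1OCOC.[Cs+] | intermediate
23 | arylcesium from addition of 22 to 21: (3S)-3-[2-cesio-3,5-bis(methoxymethoxy)-4-(3-methylbut-2-en-1-yl)phenoxy]-N-methoxy-N-methyl-3-[4-(methoxymethoxy)-3-(3-methylbut-2-en-1-yl)phenyl]propanamide | CC(C)=CCc1cc([C@H](CC(=O)N(C)OC)Oc2cc(OCOC)c(CC=C(C)C)c(OCOC)c2[Cs])ccc1OCOC | intermediate
24 | cesium (2S)-4-[methoxy(methyl)amino]-5,7-bis(methoxymethoxy)-2-[4-(methoxymethoxy)-3-(3-methylbut-2-en-1-yl)phenyl]-6-(3-methylbut-2-en-1-yl)-3,4-dihydro-2H-1-benzopyran-4-olate (C4 configuration undefined and inconsequential) | CC(C)=CCc1cc([C@@H]2CC([O-])(N(C)OC)c3c(cc(OCOC)c(CC=C(C)C)c3OCOC)O2)ccc1OCOC.[Cs+] | intermediate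
25 | (2S)-5,7-bis(methoxymethoxy)-2-[4-(methoxymethoxy)-3-(3-methylbut-2-en-1-yl)phenyl]-6-(3-methylbut-2-en-1-yl)-2,3-dihydro-4H-1-benzopyran-4-one | CC(C)=CCc1cc([C@@H]2CC(=O)c3c(cc(OCOC)c(CC=C(C)C)c3OCOC)O2)ccc1OCOC | intermediate
26 | (2S)-5,7-dihydroxy-2-[4-hydroxy-3-(3-methylbut-2-en-1-yl)phenyl]-6-(3-methylbut-2-en-1-yl)-2,3-dihydro-4H-1-benzopyran-4-one | CC(C)=CCc1cc([C@@H]2CC(=O)c3c(cc(O)c(CC=C(C)C)c3O)O2)ccc1O | target

## Step count and risks

Total step count: 14. Longest linear sequence: 8 steps (steps 1–6, 13 and 14 from resorcinol; the branch through steps 7–12, 13 and 14 is equally long).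

Steps most likely to fail:

1. Step 13 (the proposed new method). The aryl carbanion may be quenched by proton transfer (from the α-methylene of the amide or from traces of water) before it reaches the amide carbonyl. The cesium alkoxide may also fragment by retro-aldol cleavage or β-elimination before it meets the aryne. Fallback with known chemistry, setting out from 17 and 6 and coming back at 25:
   - Ketone 17 is reduced with the enantiomeric catalyst RuCl[(R,R)-TsDPEN](p-cymene) and HCO2H/Et3N to methyl (3R)-3-hydroxy-3-[4-(methoxymethoxy)-3-(3-methylbut-2-en-1-yl)phenyl]propanoate F1.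
   - Mitsunobu etherification of phenol 6 with F1 (PPh3, DIAD, toluene, 0 °C) should proceed with inversion to methyl (3S)-3-[3,5-bis(methoxymethoxy)-4-(3-methylbut-2-en-1-yl)phenoxy]-3-[4-(methoxymethoxy)-3-(3-methylbut-2-en-1-yl)phenyl]propanoate F2.
   - Saponification (LiOH, THF/H2O, 0 °C) should give (3S)-3-[3,5-bis(methoxymethoxy)-4-(3-methylbut-2-en-1-yl)phenoxy]-3-[4-(methoxymethoxy)-3-(3-methylbut-2-en-1-yl)phenyl]propanoic acid F3.
   - 1-Chloro-N,N,2-trimethylprop-1-en-1-amine should convert F3 into (3S)-3-[3,5-bis(methoxymethoxy)-4-(3-methylbut-2-en-1-yl)phenoxy]-3-[4-(methoxymethoxy)-3-(3-methylbut-2-en-1-yl)phenyl]propanoyl chloride F4.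
   - Intramolecular Friedel–Crafts acylation of F4 (SnCl4, CH2Cl2, −78 °C) onto either of the two equivalent positions ortho to the ether oxygen closes ring C and should give 25. Partial loss of MOM groups there would not matter, since step 14 removes them all.

2. Step 14. Acid may add the freed phenols across the prenyl double bonds (ring closure to chromans) or hydrate the alkenes in competition with acetal cleavage. Fallback, setting out from 25 and coming back at 26:
   - TMSOTf with 2,2'-bipyridyl (CH2Cl2, 0 °C) should exchange the aryl methoxymethyl ethers for silyl ethers through N-(methoxymethyl)bipyridinium intermediates, without free Brønsted acid. This gives (2S)-2-[3-(3-methylbut-2-en-1-yl)-4-[(trimethylsilyl)oxy]phenyl]-6-(3-methylbut-2-en-1-yl)-5,7-bis[(trimethylsilyl)oxy]-2,3-dihydro-4H-1-benzopyran-4-one F5.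
   - Addition of water then hydrolyses the three Si–O bonds to 26.

3. Step 5. The silyl triflate may cleave aryl MOM ethers, and metalation may occur at the benzylic–allylic methylene instead of the ring. Fallback, setting out from 6 and coming back at 12:
   - Bromination of 6 with NBS (CH2Cl2, −78 °C) at one of the two equivalent positions ortho to the hydroxyl should give 2-bromo-3,5-bis(methoxymethoxy)-4-(3-methylbut-2-en-1-yl)phenol F6.
   - O-Silylation with hexamethyldisilazane (THF, 60 °C) gives [2-bromo-3,5-bis(methoxymethoxy)-4-(3-methylbut-2-en-1-yl)phenoxy]trimethylsilane F7.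
   - Bromine–lithium exchange with n-BuLi (THF, −100 °C) gives [2,4-bis(methoxymethoxy)-3-(3-methylbut-2-en-1-yl)-6-[(trimethylsilyl)oxy]phenyl]lithium F8.
   - F8 should undergo 1,3 oxygen-to-carbon silyl migration (retro-Brook rearrangement) to the lithium salt of 12, which is triflated in the same flask with PhNTf2 to 13.

## Further compounds

F1 | step 13 | methyl (3R)-3-hydroxy-3-[4-(methoxymethoxy)-3-(3-methylbut-2-en-1-yl)phenyl]propanoate | CC(C)=CCc1cc([C@@H](CC(=O)OC)O)ccc1OCOC
F2 | step 13 | methyl (3S)-3-[3,5-bis(methoxymethoxy)-4-(3-methylbut-2-en-1-yl)phenoxy]-3-[4-(methoxymethoxy)-3-(3-methylbut-2-en-1-yl)phenyl]propanoate | CC(C)=CCc1cc([C@H](CC(=O)OC)Oc2cc(OCOC)c(CC=C(C)C)c(OCOC)c2)ccc1OCOC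
F3 | step 13 | (3S)-3-[3,5-bis(methoxymethoxy)-4-(3-methylbut-2-en-1-yl)phenoxy]-3-[4-(methoxymethoxy)-3-(3-methylbut-2-en-1-yl)phenyl]propanoic acid | CC(C)=CCc1cc([C@H](CC(=O)O)Oc2cc(OCOC)c(CC=C(C)C)c(OCOC)c2)ccc1OCOC
F4 | step 13 | (3S)-3-[3,5-bis(methoxymethoxy)-4-(3-methylbut-2-en-1-yl)phenoxy]-3-[4-(methoxymethoxy)-3-(3-methylbut-2-en-1-yl)phenyl]propanoyl chloride | CC(C)=CCc1cc([C@H](CC(=O)Cl)Oc2cc(OCOC)c(CC=C(C)C)c(OCOC)c2)ccc1OCOC
F5 | step 14 | (2S)-2-[3-(3-methylbut-2-en-1-yl)-4-[(trimethylsilyl)oxy]phenyl]-6-(3-methylbut-2-en-1-yl)-5,7-bis[(trimethylsilyl)oxy]-2,3-dihydro-4H-1-benzopyran-4-one | CC(C)=CCc1cc([C@@H]2CC(=O)c3c(cc(O[Si](C)(C)C)c(CC=C(C)C)c3O[Si](C)(C)C)O2)ccc1O[Si](C)(C)C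
F6 | step 5 | 2-bromo-3,5-bis(methoxymethoxy)-4-(3-methylbut-2-en-1-yl)phenol | COCOc1cc(O)c(Br)c(OCOC)c1CC=C(C)C
F7 | step 5 | [2-bromo-3,5-bis(methoxymethoxy)-4-(3-methylbut-2-en-1-yl)phenoxy]trimethylsilane | COCOc1cc(O[Si](C)(C)C)c(Br)c(OCOC)c1CC=C(C)C
F8 | step 5 | [2,4-bis(methoxymethoxy)-3-(3-methylbut-2-en-1-yl)-6-[(trimethylsilyl)oxy]phenyl]lithium | COCOc1cc(O[Si](C)(C)C)c([Li])c(OCOC)c1CC=C(C)C
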